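## The problem

Target 12, 4-bromo-3-butyl-5-(dibromomethylene)furan-2(5H)-one, is a single five-membered lactone (O1, carbonyl C2, C3 with the butyl group, C4 with bromine, C5) whose C5 carries the exocyclic dibromomethylene carbon C6. There is no stereocenter, and because C6 bears two identical bromines the C5=C6 bond has no configuration either. Geometry matters only in intermediates with one substituent on C6, and the plan must either control it or let it converge. The real difficulty is regiochemical: three vinylic bromines must be placed at C4 and C6 of a cross-conjugated dienyl lactone without touching the allylic C1' methylene of the butyl chain or the lactone carbonyl. The ring tolerates little rough treatment. C4–Br is a vinylogous acyl bromide that undergoes addition–elimination with nucleophiles and oxidative addition to zerovalent palladium, the enol lactone opens with hydroxide or alkoxide, and the C1' hydrogens are lost under radical bromination. Bromine should therefore be on C4 before the ring exists, and the C6 bromines should come late, by ionic chemistry under mild, non-nucleophilic conditions. The enabling feature is C5: it is bonded to O1 and to the bromine-bearing C4 and doubly bonded to C6, which is the pattern left when a carboxylate oxygen adds to the inner carbon of an alkyne attached to a bromoalkene. C2, C3 and C4 with their substituents then map onto 3,3-dibromo-2-butylacrylic acid 6, in which one geminal bromine is the leaving group for C4–C5 bond formation and the other stays as the C4 bromine.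

## Retrosynthesis

The first cut removes one C6–Br bond of 12. Bromine addition across C5=C6 of bromomethylene lactone 10 gives tribromide 11, and loss of HBr returns the alkene with the second bromine on C6. This addition–elimination pair is standard for 5-alkylidenebutenolides and poses no regiochemical question, because C6 of 11 holds the only hydrogen β to the C5 bromide. The neighbouring option, bringing both C6 bromines in with the alkyne carbon, has no workable reagent. Precursor 10 has one bromine fewer; the forward step must brominate the exocyclic enol-ester alkene in preference to the electron-poor C3=C4 bond and must leave C1' alone.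

The remaining C6–Br bond of 10 is exchanged for a C6–Si bond, giving vinylsilane 9. Silicon is preferred over hydrogen at C6 for three reasons. Ipso-bromodesilylation reaches 10 in one operation, where a 5-methylene lactone would need a full bromination–dehydrobromination cycle. The silyl group makes the alkyne partner a liquid, monofunctional reagent (7) instead of acetylene. It also steers the ring closure of the key step to C5. The forward reaction asks bromine to attack C6, which both the β-silicon effect and the lone pair on O1 favour.

Vinylsilane 9 is cut at C4–C5 and O1–C5. This removes the ring and leads, by way of enynoic acid 8, to acid 6 and ethynyltrimethylsilane 7. Compared with cutting O1–C2 (lactonization of a 4-oxo acid followed by ring bromination), the C4 bromine is already present in 6, so no bromination has to distinguish C4 from C6 or C1'. Compared with cutting C3–C4, the tetrasubstituted C3=C4 alkene is carried in from an acyclic precursor that has no geometry to set. Acid 6 has seven carbons, no ring and no stereo-element. The forward reaction must couple only the bromine cis to the carboxyl group, stop after one alkynylation, and close in the 5-exo rather than the 6-endo mode.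

Acid 6 goes back to its ethyl ester 4 (ester C–O bond, via lithium salt 5). Ester 4 goes back to ethyl 2-oxohexanoate 1 and carbon tetrabromide 2 by cutting the C2=C3 double bond, the dibromomethylene carbon arriving as ylide 3. A ketone-to-dibromoalkene olefination is preferred over halogenation of an alkynoate because it puts both bromines on one carbon by construction and creates no alkene geometry. Both 1 and 2 are catalogue compounds. The forward steps need an olefination of an activated ketone beside an ester, and an ester hydrolysis that leaves the β,β-dibromoacrylate intact.

## Roads not taken

Alternative 1: Ring expansion of a squaric acid derivative. The cut is O1–C2: the lactone is traced to a hydroxy vinylketene, the ring-opened form of 2-butyl-4-(dibromomethyl)-4-hydroxy-3-isopropoxycyclobut-2-en-1-one A2. A2 would come from diisopropyl squarate A3 by exchange of one isopropoxy group for butyl and addition of LiCHBr2 to the more electrophilic carbonyl. On heating, A2 should open electrocyclically, the tertiary hydroxyl should add to the ketene carbon, and tautomerization should give 3-butyl-5-(dibromomethyl)-4-isopropoxyfuran-2(5H)-one A1.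
- Merits: the key step is thermal and metal-free, the ring substituents are fixed by the order of additions to A3, and both C6 bromines arrive together.
- Weak points: A1 has the wrong C4 substituent and the wrong oxidation level. The isopropoxy group must be hydrolysed and replaced by bromine, and C5 is sp3 with a hydrogen, so the C5=C6 bond still has to be made by bromination at C5 and dehydrobromination. LiCHBr2 is a thermally fragile carbenoid, and the alkoxide it forms sits next to a CHBr2 group and can displace bromide before it is protonated.
- Comparison: this road is better in that it never has to distinguish two geminal bromines, which is the one real selectivity question of the chosen plan. The chosen plan closes the ring with C4–Br and the C5=C6 unsaturation already in place and needs five steps where this road needs roughly eight.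

Alternative 2: Dieckmann closure to a tetronic acid. The cut is C3–C4. Methyl 2-(hexanoyloxy)propanoate A5 is treated with LiN(SiMe3)2; the enolate of the hexanoyl ester attacks the methyl ester carbonyl and closes 3-butyl-4-hydroxy-5-methylfuran-2(5H)-one A4.
- Merits: the materials are the cheapest of all four roads, the ring closure is robust and scalable, there is no metal and no site selectivity, and the butyl group is unambiguously at C3.
- Weak points: everything difficult is postponed. The C4 hydroxyl must be exchanged for bromine to give 4-bromo-3-butyl-5-methylfuran-2(5H)-one A6. Then the saturated C5–CH3 unit of A6 must be raised to C5=CBr2: a C5=C6 double bond must be introduced (radical bromination at C5, in competition with the allylic C1' position, then elimination), followed by two bromination–dehydrobromination cycles.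
- Comparison: this road is clearly better in cost and in the reliability of ring formation. The chosen plan has the C4 bromine and the exocyclic unsaturation present at ring closure, avoids radical bromination altogether, and is about three steps shorter.

Alternative 3: Carbonylative lactonization of a β-iodo enone. The cuts are C2–C3 and C2–O1, the carbonyl carbon coming from CO. Zerovalent palladium formed from Pd(PPh3)2Cl2 inserts into the C–I bond of (E)-3-bromo-4-iodooct-3-en-2-one A8, CO inserts, and the enol oxygen of the methyl ketone captures the acylpalladium to give 4-bromo-3-butyl-5-methylenefuran-2(5H)-one A7.
- Merits: this is the closest competitor. The ring arrives with C4–Br and the exocyclic alkene in place, and site selection rests on C–I against C–Br, which is intrinsically more reliable than telling two geminal bromines apart. In that respect it is better than the chosen plan.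
- Weak points: A8 is a stereodefined tetrasubstituted bromo-iodo enone with iodine cis to the acetyl group. Electrophilic iodobromination of the corresponding ynone would place the halogens the other way round, and conjugate hydroiodination followed by α-bromination risks loss of geometry, so the precursor is harder to make than the key step is to run. The step needs CO handling. The enol oxygen must compete with other acylpalladium pathways. A7 carries an unsubstituted exocyclic methylene that polymerizes easily and needs two full bromination–dehydrobromination cycles.
- Comparison: the chosen plan has a two-step precursor synthesis from catalogue compounds, no gas handling, and a silicon handle on C6 that replaces one of those cycles by a single ipso-substitution.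

Key step: step 3

Remark: the C5=C6 configuration of 10 is drawn Z (bromine syn to O1); should the E isomer form as well, it is carried on, because both isomers give the same tribromide 11 and the same target.

## Route

Step 1
Reactants: 1 ethyl 2-oxohexanoate; 2 carbon tetrabromide
Product: 4 ethyl 3,3-dibromo-2-butylacrylate, via (dibromomethylene)triphenylphosphorane 3 (not isolated)
Conditions: PPh3 (4 equiv), CBr4 (2 equiv), CH2Cl2, 0 °C; then 1, 0 °C to rt
Reagents that add atoms: none
Why: Ramirez dibromoolefination (first stage of the Corey–Fuchs sequence): PPh3 and 2 form ylide 3, which undergoes a Wittig reaction with the ketone carbonyl of 1, activated by the adjacent ester. The ester carbonyl is not attacked, and a geminal dibromoalkene has no geometry to control.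

Step 2
Reactants: 4 ethyl 3,3-dibromo-2-butylacrylate
Product: 6 3,3-dibromo-2-butylacrylic acid, via lithium 3,3-dibromo-2-butylacrylate 5 (not isolated)
Conditions: LiOH·H2O (2 equiv), THF/H2O, 0 °C to rt; then 1 M HCl
Reagents that add atoms: lithium hydroxide, [Li+].[OH-]
Why: Saponification by hydroxide attack at the ester carbonyl gives carboxylate 5, which is protonated on acidification. The fully substituted alkene has no α-hydrogen, so dehydrobromination is impossible, and low temperature keeps conjugate attack at the dibromo carbon slow.

Step 3
Reactants: 6 3,3-dibromo-2-butylacrylic acid; 7 ethynyltrimethylsilane
Product: 9 (Z)-4-bromo-3-butyl-5-[(trimethylsilyl)methylene]furan-2(5H)-one, via (E)-3-bromo-2-butyl-5-(trimethylsilyl)pent-2-en-4-ynoic acid 8 (not isolated)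
Conditions: Pd(PPh3)4 (5 mol %), CuI (10 mol %), Et3N (3 equiv), MeCN, rt; 7 (1.05 equiv) added slowly
Reagents that add atoms: none
Why: Zerovalent palladium inserts into the C–Br bond of the triethylammonium salt of 6 that lies cis to the carboxylate, the alkynylcopper species Me3SiC≡CCu formed from 7, CuI and Et3N transmetalates, and reductive elimination forms the C4–C5 bond of enynoic acid 8 (Sonogashira coupling). The carboxylate of 8 then attacks the metal-coordinated triple bond at its inner carbon in a 5-exo-dig closure that forms O1–C5 and the lactone ring, and protonolysis of the vinyl–metal bond by triethylammonium releases 9. The closest known reaction type is the tandem Sonogashira coupling–lactonization of (Z)-3-haloacrylic acids with terminal alkynes to (Z)-5-ylidenefuran-2(5H)-ones. No stereocenter is formed; the Z geometry (silicon syn to O1) follows from anti addition of oxygen and metal across the alkyne and protonolysis with retention. Three selectivities are needed: the site of oxidative addition, a single alkynylation, and 5-exo over 6-endo closure. The first is secured by the carboxylate, which binds palladium and delivers it to the cis C–Br bond through a five-membered palladacycle; an acid coupled at the trans bromine cannot cyclize and is removed from neutral 9 by a NaHCO3 wash. The second rests on the higher reactivity of a geminal dibromoalkene compared with the remaining hindered C4–Br bond, with 7 kept limiting by slow addition. The third is set by silicon, which stabilizes positive charge at the inner (β) alkyne carbon and shields the outer one.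

Step 4
Reactants: 9 (Z)-4-bromo-3-butyl-5-[(trimethylsilyl)methylene]furan-2(5H)-one
Product: 10 (Z)-4-bromo-5-(bromomethylene)-3-butylfuran-2(5H)-one
Conditions: Br2 (1.05 equiv), CH2Cl2, −78 to 0 °C, dark
Reagents that add atoms: bromine, BrBr
Why: Electrophilic ipso-bromodesilylation of a vinylsilane: bromine attacks C6, the positive charge at C5 is stabilized by the β-silicon and by O1, and loss of Me3SiBr restores the C5=C6 bond. The silyl-substituted enol-ester alkene is far more nucleophilic than the C3=C4 bond or the product, so one equivalent of bromine should be consumed selectively.

Step 5
Reactants: 10 (Z)-4-bromo-5-(bromomethylene)-3-butylfuran-2(5H)-one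
Product: 12 4-bromo-3-butyl-5-(dibromomethylene)furan-2(5H)-one, via 4,5-dibromo-3-butyl-5-(dibromomethyl)furan-2(5H)-one 11 (not isolated)
Conditions: Br2 (1.05 equiv), CH2Cl2, 0 °C to rt, dark; then Et3N (1.2 equiv), 0 °C
Reagents that add atoms: bromine, BrBr
Why: Ionic addition of bromine to the exocyclic enol-ester alkene gives tribromide 11, and Et3N removes HBr across C5–C6, where C6 carries the only β-hydrogen; this bromination–dehydrobromination sequence is well established for 5-alkylidenebutenolides. C5 of 11 is a transient, racemic stereocenter that is destroyed in the elimination, and the product has no alkene geometry.

## Compound list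

1 | ethyl 2-oxohexanoate | CCCCC(=O)C(=O)OCC | starting material
2 | carbon tetrabromide | BrC(Br)(Br)Br | starting material
3 | (dibromomethylene)triphenylphosphorane | BrC(Br)=P(c1ccccc1)(c1ccccc1)c1ccccc1 | intermediate
4 | ethyl 3,3-dibromo-2-butylacrylate | CCCCC(C(=O)OCC)=C(Br)Br | intermediate
5 | lithium 3,3-dibromo-2-butylacrylate | CCCCC(C(=O)[O-])=C(Br)Br.[Li+] | intermediate
6 | 3,3-dibromo-2-butylacrylic acid | CCCCC(C(=O)O)=C(Br)Br | intermediate
7 | ethynyltrimethylsilane | C#C[Si](C)(C)C | starting material
8 | (E)-3-bromo-2-butyl-5-(trimethylsilyl)pent-2-en-4-ynoic acid | CCCC/C(C(=O)O)=C(\Br)C#C[Si](C)(C)C | intermediate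
9 | (Z)-4-bromo-3-butyl-5-[(trimethylsilyl)methylene]furan-2(5H)-one | CCCCC1=C(Br)/C(=C/[Si](C)(C)C)OC1=O | intermediate
10 | (Z)-4-bromo-5-(bromomethylene)-3-butylfuran-2(5H)-one | CCCCC1=C(Br)/C(=C/Br)OC1=O | intermediate
11 | 4,5-dibromo-3-butyl-5-(dibromomethyl)furan-2(5H)-one (racemic) | CCCCC1=C(Br)C(Br)(C(Br)Br)OC1=O | intermediate
12 | 4-bromo-3-butyl-5-(dibromomethylene)furan-2(5H)-one | CCCCC1=C(Br)C(=C(Br)Br)OC1=O | target

## Step count and risks

Total step count: 5. Longest linear sequence: 5 steps (1 to 4 to 6 to 9 to 10 to 12).

Least certain steps:

Step 3 (key step). Oxidative addition at the bromine trans to the carboxylate, or a second alkynylation at the C–Br bond meant to survive as C4–Br, would divert material before or after ring closure. Closure in the 6-endo mode, or copper-mediated loss of silicon from the alkyne, would give the wrong ring or the wrong C6 substituent. The fallback separates coupling from ring closure and closes the ring with an electrophile instead of a metal. Setting out from 6, Negishi coupling with bromo[(trimethylsilyl)ethynyl]zinc F1 (from 7, BuLi and ZnBr2; 2 equiv, the first deprotonating the acid; Pd(PPh3)4, THF, 0 °C to rt) should stop at acid 8, which is then isolated by acid–base extraction. NBS with KHCO3 in MeCN should then induce 5-exo bromolactonization, with bromonium formation at the silicon-bearing carbon and anti attack of the carboxylate at the inner carbon, to give (E)-4-bromo-5-[bromo(trimethylsilyl)methylene]-3-butylfuran-2(5H)-one F2. Bromodesilylation of F2 with Br2 in CH2Cl2 should give 12 directly, so the fallback comes back to the route at 12 and bypasses 9, 10 and 11.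

Step 5. Substitution or hydrolysis of the acylal-type C5 bromide of 11 before elimination, or addition–elimination of the amine at C4 of 11 or 12, would compete with dehydrobromination. Slow bromine addition to the doubly deactivated alkene would leave room for radical bromination at C1'. The fallback replaces base-induced elimination by acid-induced dehydration. Setting out from 10, NBS in aqueous acetone should give 4-bromo-3-butyl-5-(dibromomethyl)-5-hydroxyfuran-2(5H)-one F3, water capturing the C5 cation, and dehydration of F3 in concentrated H2SO4 should give the exocyclic alkene; the fallback comes back to the route at 12.

Step 4. Loss of HBr instead of Me3SiBr from the bromine adduct would leave silicon on C6, and protodesilylation by adventitious HBr followed by bromination of the resulting methylene lactone would give mixed C6 substitution patterns. The fallback removes silicon with a proton first and brominates afterwards. Setting out from 9, CF3CO2H in CH2Cl2 should protodesilylate (ipso protonation at C6, loss of the silyl group) to 4-bromo-3-butyl-5-methylenefuran-2(5H)-one F4 (identical with A7). Br2 in CH2Cl2 should then add to give 4,5-dibromo-5-(bromomethyl)-3-butylfuran-2(5H)-one F5, which is not isolated, and Et3N should remove HBr to give 10, where the route is rejoined.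

Step 2. Conjugate addition of hydroxide at the dibromo carbon followed by loss of bromide (the ester is a vinylogous acyl bromide) would compete with attack at the hindered ester carbonyl. The fallback cleaves the O–ethyl bond instead of the acyl–oxygen bond. Setting out from 4, Me3SiI in CHCl3 at 50 °C should dealkylate the ester by SN2 attack of iodide at the ethyl group to give trimethylsilyl 3,3-dibromo-2-butylacrylate F6, which is hydrolysed on aqueous work-up to 6, where the route is rejoined.

## Further compounds

F1 | step 3 | bromo[(trimethylsilyl)ethynyl]zinc | C[Si](C)(C)C#C[Zn]Br
F2 | step 3 | (E)-4-bromo-5-[bromo(trimethylsilyl)methylene]-3-butylfuran-2(5H)-one | CCCCC1=C(Br)/C(=C(\Br)[Si](C)(C)C)OC1=O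
F3 | step 5 | 4-bromo-3-butyl-5-(dibromomethyl)-5-hydroxyfuran-2(5H)-one (racemic) | CCCCC1=C(Br)C(O)(C(Br)Br)OC1=O
F4 | step 4 | 4-bromo-3-butyl-5-methylenefuran-2(5H)-one | CCCCC1=C(Br)C(=C)OC1=O
F5 | step 4 | 4,5-dibromo-5-(bromomethyl)-3-butylfuran-2(5H)-one (racemic) | CCCCC1=C(Br)C(Br)(CBr)OC1=O
F6 | step 2 | trimethylsilyl 3,3-dibromo-2-butylacrylate | CCCCC(C(=O)O[Si](C)(C)C)=C(Br)Br
A1 | alternative 1 | 3-butyl-5-(dibromomethyl)-4-isopropoxyfuran-2(5H)-one (racemic) | CCCCC1=C(OC(C)C)C(C(Br)Br)OC1=O
A2 | alternative 1 | 2-butyl-4-(dibromomethyl)-4-hydroxy-3-isopropoxycyclobut-2-en-1-one (racemic) | CCCCC1=C(OC(C)C)C(O)(C(Br)Br)C1=O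
A3 | alternative 1 | diisopropyl squarate | CC(C)OC1=C(OC(C)C)C(=O)C1=O
A4 | alternative 2 | 3-butyl-4-hydroxy-5-methylfuran-2(5H)-one (racemic) | CCCCC1=C(O)C(C)OC1=O
A5 | alternative 2 | methyl 2-(hexanoyloxy)propanoate (racemic) | CCCCCC(=O)OC(C)C(=O)OC
A6 | alternative 2 | 4-bromo-3-butyl-5-methylfuran-2(5H)-one (racemic) | CCCCC1=C(Br)C(C)OC1=O
A7 | alternative 3 | 4-bromo-3-butyl-5-methylenefuran-2(5H)-one | CCCCC1=C(Br)C(=C)OC1=O
A8 | alternative 3 | (E)-3-bromo-4-iodooct-3-en-2-one | CCCC/C(I)=C(\Br)C(C)=O
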